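**Retrosynthetic overview**
1. Target 28 ⇐ 14-deoxy ester 27 by a last-step SeO2 hydroxylation of the C10 methyl group, which also fixes the 9E alkene; 27 ⇐ diol lactone 25 + acid 5 (ester at O4).
2. 25 ⇐ cyclodecadienone lactone 19: C6–OH by enantioselective β-borylation/oxidation, C4–OH by 1,3-anti reduction, α-methylene by Mannich methylenation.
3. 19 ⇐ tricyclic tertiary homoallylic alcohol 18 by the key ring expansion: β-scission of the ring-fusion bond of a 6-6 alkoxy radical (new, non-pericyclic).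
4. 18 ⇐ enone 15 by reductive aldol closure of ring B, directed reduction and lactonisation; 15 ⇐ Diels–Alder adduct 9 + Me3SiCH2MgCl + fumaryl chloride 12.
5. Ring order: ring A (Diels–Alder) → ring B (reductive aldol) → γ-lactone → ten-membered ring (cleavage of the A/B fusion bond); acid 5 comes from ethyl but-2-ynoate.

Assumption: the (R)-configured oxazaborolidinium catalyst is taken to give (1S,2R)-9 and the ligand in step 12 is used as the enantiomer that delivers (6R)-21; every other stereocentre is relayed from C1 of 9.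

**Side chain**

Step 1
Reactants: 1 ethyl but-2-ynoate
Product: 3 ethyl (2Z)-2-(hydroxymethyl)but-2-enoate, via vinylalane 2 (not isolated)
Conditions: iBu2AlH, N-methylmorpholine N-oxide, THF, 0 °C; then CH2O (gas), 0 °C → rt
Reagents that add atoms: formaldehyde (C=O); diisobutylaluminium hydride (CC(C)C[AlH]CC(C)C; Al held only in 2)
Why: syn-hydroalumination places Al at C2 and H at C3, and the α-alumino acrylate adds to formaldehyde with retention, so CO2Et and CH3 end cis (vinylalumination, a Baylis–Hillman-type hydroxymethylation).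

Step 2
Reactants: 3 ethyl (2Z)-2-(hydroxymethyl)but-2-enoate
Product: 4 (2Z)-2-(hydroxymethyl)but-2-enoic acid
Conditions: LiOH, THF/H2O, 0 °C; then 1 M HCl
Reagents that add atoms: lithium hydroxide ([Li+].[OH-])
Why: cold saponification of the ethyl ester leaves the Z-trisubstituted alkene untouched (ester hydrolysis).

Step 3
Reactants: 4 (2Z)-2-(hydroxymethyl)but-2-enoic acid
Product: 5 (2Z)-2-[(acetyloxy)methyl]but-2-enoic acid
Conditions: Ac2O, pyridine, CH2Cl2, 0 °C → rt; aqueous work-up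
Reagents that add atoms: acetic anhydride (CC(=O)OC(C)=O)
Why: O-acetylation of the primary allylic alcohol without a nucleophilic catalyst avoids allylic transposition, and any mixed anhydride is hydrolysed on work-up (acylation).

**Core**

Step 4
Reactants: 6 3-methylbut-2-enal
Product: 7 triethyl{[(1E)-3-methylbuta-1,3-dien-1-yl]oxy}silane
Conditions: Et3SiOTf, Et3N, Et2O, 0 °C → rt
Reagents that add atoms: triethylsilyl trifluoromethanesulfonate (CC[Si](CC)(CC)OS(=O)(=O)C(F)(F)F)
Why: soft enolisation removes a γ-methyl proton and O-silylation gives the (E)-1-silyloxy diene (silyl dienol ether formation).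

Step 5
Reactants: 7 triethyl{[(1E)-3-methylbuta-1,3-dien-1-yl]oxy}silane; 8 methyl acrylate
Product: 9 methyl (1S,2R)-4-methyl-2-[(triethylsilyl)oxy]cyclohex-3-ene-1-carboxylate
Conditions: (R)-oxazaborolidinium triflimide (10 mol %; from (R)-3,3-diphenyl-1-(o-tolyl)tetrahydro-1H,3H-pyrrolo[1,2-c][1,3,2]oxazaborole + Tf2NH), CH2Cl2, −78 °C
Reagents that add atoms: none
Why: enantioselective Diels–Alder reaction in which the 1-silyloxy and 3-methyl groups both direct the ester carbon next to C–OSi, the endo transition state gives the cis 1,2-relationship, and the catalyst shields one acrylate face to set C1 as S (hence C2 as R).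

Step 6
Reactants: 9 methyl (1S,2R)-4-methyl-2-[(triethylsilyl)oxy]cyclohex-3-ene-1-carboxylate
Product: 11 triethyl({(1R,6R)-3-methyl-6-[3-(trimethylsilyl)prop-1-en-2-yl]cyclohex-2-en-1-yl}oxy)silane, via carbinol 10 (not isolated)
Conditions: Me3SiCH2MgCl (3 equiv), CeCl3, THF, −78 °C → rt; then SiO2, CH2Cl2, rt
Reagents that add atoms: (trimethylsilyl)methylmagnesium chloride (C[Si](C)(C)C[Mg]Cl)
Why: double addition of the non-basic organocerium reagent to the ester and Peterson elimination of one silanol give the 2-substituted allylsilane without epimerising the ring stereocentre (Bunnelle-type allylsilane synthesis).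

Step 7
Reactants: 11 triethyl({(1R,6R)-3-methyl-6-[3-(trimethylsilyl)prop-1-en-2-yl]cyclohex-2-en-1-yl}oxy)silane; 12 fumaryl chloride
Product: 14 methyl (2E)-6-[(1R,2R)-2-hydroxy-4-methylcyclohex-3-en-1-yl]-4-oxohepta-2,6-dienoate, via acyl chloride 13 (not isolated)
Conditions: 12 (3 equiv), AlCl3 (1.1 equiv), CH2Cl2, −78 °C; then MeOH, 0 °C → rt
Reagents that add atoms: methanol (CO)
Why: Sakurai-type acylation in which the allylsilane attacks the acylium complex at its CH2 terminus and loses Me3Si to give the β,γ-unsaturated ketone regiospecifically, after which methanol esterifies the second acid chloride and the HCl formed cleaves the Et3Si ether.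

Step 8
Reactants: 14 methyl (2E)-6-[(1R,2R)-2-hydroxy-4-methylcyclohex-3-en-1-yl]-4-oxohepta-2,6-dienoate
Product: 15 methyl (2E)-6-[(1R)-4-methyl-2-oxocyclohex-3-en-1-yl]-4-oxohepta-2,6-dienoate
Conditions: MnO2, CH2Cl2, rt
Reagents that add atoms: none
Why: MnO2 oxidises only the allylic secondary alcohol under neutral conditions, so the α-stereocentre and the deconjugated exo-methylene ketone survive (allylic oxidation).

Step 9
Reactants: 15 methyl (2E)-6-[(1R)-4-methyl-2-oxocyclohex-3-en-1-yl]-4-oxohepta-2,6-dienoate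
Product: 16 methyl 2-[(1S,4aR,8aS)-8a-hydroxy-7-methyl-4-methylidene-2-oxo-1,2,3,4,4a,5,6,8a-octahydronaphthalen-1-yl]acetate
Conditions: [(Ph3P)CuH]6 (0.4 equiv), toluene, −40 → 0 °C; aq. NH4Cl
Reagents that add atoms: none
Why: Cu–H adds hydride β to the side-chain ketone and the resulting (Z)-copper enolate closes ring B on the ring ketone through a chelated chair transition state (reductive aldol cyclisation), giving the cis-fused ketol with 8a-OH axial and the CH2CO2Me group equatorial, both fixed relative to C4a.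

Step 10
Reactants: 16 methyl 2-[(1S,4aR,8aS)-8a-hydroxy-7-methyl-4-methylidene-2-oxo-1,2,3,4,4a,5,6,8a-octahydronaphthalen-1-yl]acetate
Product: 18 (3aS,5aR,9aS,9bR)-9a-hydroxy-8-methyl-5-methylidene-3a,4,5,5a,6,7,9a,9b-octahydronaphtho[2,1-b]furan-2(1H)-one, via diol ester 17 (not isolated)
Conditions: Me4NBH(OAc)3, MeCN/AcOH, −30 °C; then pyridinium p-toluenesulfonate (cat.), toluene, 60 °C
Reagents that add atoms: none
Why: the 8a-alkoxyborohydride delivers hydride intramolecularly to C2 (Evans–Saksena 1,3-anti reduction) to give the equatorial 2-OH trans to the adjacent side chain, and only this secondary alcohol lactonises, giving the trans-fused γ-lactone.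

Step 11
Reactants: 18 (3aS,5aR,9aS,9bR)-9a-hydroxy-8-methyl-5-methylidene-3a,4,5,5a,6,7,9a,9b-octahydronaphtho[2,1-b]furan-2(1H)-one
Product: 19 (3aR,5Z,9Z,11aS)-6,10-dimethyl-3,3a,7,8,11,11a-hexahydrocyclodeca[b]furan-2,4-dione
Conditions: [Ir(dF(CF3)ppy)2(5,5′-d(CF3)bpy)]PF6 (2 mol %; dF(CF3)ppy = cyclometalated 2-(2,4-difluorophenyl)-5-(trifluoromethyl)pyridine, d(CF3)bpy = 5,5′-bis(trifluoromethyl)-2,2′-bipyridine), 2,4,6-triisopropylbenzenethiol (20 mol %), tetrabutylphosphonium dimethyl phosphate (25 mol %), PhCF3, blue LEDs, 25 °C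
Reagents that add atoms: none
Why: Proposed new method: the excited iridium complex and the phosphate base homolyse the tertiary O–H bond of 18 by proton-coupled electron transfer, the alkoxy radical cleaves the C9a–C5a fusion bond because only that β-scission gives an allyl radical (and a conjugated enone), and the thiol returns the hydrogen to the CH2 terminus while reduced iridium and the protonated base regenerate the thiol, so the 6-6 carbinol isomerises redox-neutrally to the ten-membered dienone with both existing stereocentres untouched; the closest known reactions are photocatalytic ring-opening isomerisations of cyclic tertiary alcohols and hypoiodite alkoxy-radical fragmentations of fused carbinols.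

Step 12
Reactants: 19 (3aR,5Z,9Z,11aS)-6,10-dimethyl-3,3a,7,8,11,11a-hexahydrocyclodeca[b]furan-2,4-dione
Product: 21 (3aR,6R,9Z,11aS)-6-hydroxy-6,10-dimethyl-3,3a,5,6,7,8,11,11a-octahydrocyclodeca[b]furan-2,4-dione, via boronate 20 (not isolated)
Conditions: CuCl (5 mol %), NaOtBu (10 mol %), C2-symmetric 2,3-bis(tert-butylmethylphosphino)quinoxaline (6 mol %; using the enantiomer that gives the (6R)-alcohol), B2pin2, MeOH, THF, 0 °C → rt; then H2O2, pH 7 buffer, 0 °C
Reagents that add atoms: bis(pinacolato)diboron (CC1(C)OB(OC1(C)C)B1OC(C)(C)C(C)(C)O1; boron held only in 20); hydrogen peroxide (OO)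
Why: ligand-controlled copper–boryl conjugate addition to the β,β-disubstituted enone sets the C6 quaternary centre, and stereoretentive C–B oxidation gives the (6R) tertiary alcohol (asymmetric β-borylation/oxidation).

Step 13
Reactants: 21 (3aR,6R,9Z,11aS)-6-hydroxy-6,10-dimethyl-3,3a,5,6,7,8,11,11a-octahydrocyclodeca[b]furan-2,4-dione
Product: 22 (3aS,4S,6R,9Z,11aS)-4,6-dihydroxy-6,10-dimethyl-3a,4,5,6,7,8,11,11a-octahydrocyclodeca[b]furan-2(3H)-one
Conditions: Me4NBH(OAc)3, MeCN/AcOH, −20 °C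
Reagents that add atoms: none
Why: the borohydride bound to the C6 hydroxyl reduces the C4 ketone intramolecularly through a chair transition state (Evans–Saksena reduction), giving the 1,3-anti diol and hence (4S).

Step 14
Reactants: 22 (3aS,4S,6R,9Z,11aS)-4,6-dihydroxy-6,10-dimethyl-3a,4,5,6,7,8,11,11a-octahydrocyclodeca[b]furan-2(3H)-one
Product: 25 (3aS,4S,6R,9Z,11aS)-4,6-dihydroxy-6,10-dimethyl-3-methylidene-3a,4,5,6,7,8,11,11a-octahydrocyclodeca[b]furan-2(3H)-one, via Mannich base 23 (not isolated), via ammonium iodide 24 (not isolated)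
Conditions: LiN(iPr)2 (4.5 equiv, substrate added to base), THF, −78 °C; CH2=NMe2+ I−, −78 → 0 °C; then MeI, MeOH, rt; then aq. NaHCO3, CH2Cl2, rt
Reagents that add atoms: dimethyl(methylidene)ammonium iodide (C=[N+](C)C.[I-]); iodomethane (CI; methyl held only in 24)
Why: the lactone enolate (both hydroxyls carried as lithium alkoxides) undergoes a Mannich reaction with the iminium salt, and quaternisation followed by elimination of trimethylamine unveils the α-methylene lactone without touching a stereocentre (Eschenmoser methylenation).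

Step 15
Reactants: 25 (3aS,4S,6R,9Z,11aS)-4,6-dihydroxy-6,10-dimethyl-3-methylidene-3a,4,5,6,7,8,11,11a-octahydrocyclodeca[b]furan-2(3H)-one; 5 (2Z)-2-[(acetyloxy)methyl]but-2-enoic acid
Product: 27 (3aR,4S,6R,9Z,11aS)-6-hydroxy-6,10-dimethyl-3-methylidene-2-oxo-2,3,3a,4,5,6,7,8,11,11a-decahydrocyclodeca[b]furan-4-yl (2Z)-2-[(acetyloxy)methyl]but-2-enoate, via mixed anhydride 26 (not isolated)
Conditions: 5, 2,4,6-Cl3C6H2COCl, Et3N, toluene, rt; then 25, 80 °C
Reagents that add atoms: 2,4,6-trichlorobenzoyl chloride (ClC(=O)c1c(Cl)cc(Cl)cc1Cl; held only in 26)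
Why: Yamaguchi mixed-anhydride esterification run without a nucleophilic catalyst acylates the secondary 4-OH (the tertiary 6-OH is inert) and keeps the Z geometry of the angelate-type acid.

Step 16
Reactants: 27 (3aR,4S,6R,9Z,11aS)-6-hydroxy-6,10-dimethyl-3-methylidene-2-oxo-2,3,3a,4,5,6,7,8,11,11a-decahydrocyclodeca[b]furan-4-yl (2Z)-2-[(acetyloxy)methyl]but-2-enoate
Product: 28 (3aR,4S,6R,9E,11aS)-6-hydroxy-10-(hydroxymethyl)-6-methyl-3-methylidene-2-oxo-2,3,3a,4,5,6,7,8,11,11a-decahydrocyclodeca[b]furan-4-yl (2Z)-2-[(acetyloxy)methyl]but-2-enoate (CNP0313132.1)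
Conditions: SeO2 (0.5 equiv), tBuOOH (3 equiv), CH2Cl2, rt
Reagents that add atoms: selenium dioxide (O=[Se]=O); tert-butyl hydroperoxide (CC(C)(C)OO)
Why: the SeO2 ene reaction/[2,3]-shift (Riley allylic oxidation) hydroxylates the C10 methyl of the only electron-rich alkene, and the sigmatropic step places CH2OH trans to C8 whatever the starting 9,10-geometry, giving the 9E alkene of the target.

**Compound list**
1 | ethyl but-2-ynoate | CCOC(=O)C#CC | starting material
2 | ethyl (2E)-2-(diisobutylalumanyl)but-2-enoate | CCOC(=O)/C(=C\C)[Al](CC(C)C)CC(C)C | intermediate (not isolated)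
3 | ethyl (2Z)-2-(hydroxymethyl)but-2-enoate | CCOC(=O)/C(=C\C)CO | intermediate
4 | (2Z)-2-(hydroxymethyl)but-2-enoic acid | OC(=O)/C(=C\C)CO | intermediate
5 | (2Z)-2-[(acetyloxy)methyl]but-2-enoic acid | OC(=O)/C(=C\C)COC(C)=O | intermediate
6 | 3-methylbut-2-enal | CC(C)=CC=O | starting material
7 | triethyl{[(1E)-3-methylbuta-1,3-dien-1-yl]oxy}silane | CC(=C)/C=C/O[Si](CC)(CC)CC | intermediate
8 | methyl acrylate | COC(=O)C=C | starting material
9 | methyl (1S,2R)-4-methyl-2-[(triethylsilyl)oxy]cyclohex-3-ene-1-carboxylate | COC(=O)[C@H]1CCC(C)=C[C@H]1O[Si](CC)(CC)CC | intermediate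
10 | 2-{(1S,2R)-4-methyl-2-[(triethylsilyl)oxy]cyclohex-3-en-1-yl}-1,3-bis(trimethylsilyl)propan-2-ol | C[Si](C)(C)CC(O)(C[Si](C)(C)C)[C@H]1CCC(C)=C[C@H]1O[Si](CC)(CC)CC | intermediate (not isolated)
11 | triethyl({(1R,6R)-3-methyl-6-[3-(trimethylsilyl)prop-1-en-2-yl]cyclohex-2-en-1-yl}oxy)silane | C[Si](C)(C)CC(=C)[C@H]1CCC(C)=C[C@H]1O[Si](CC)(CC)CC | intermediate
12 | fumaryl chloride | ClC(=O)/C=C/C(Cl)=O | starting material
13 | (2E)-6-{(1R,2R)-4-methyl-2-[(triethylsilyl)oxy]cyclohex-3-en-1-yl}-4-oxohepta-2,6-dienoyl chloride | ClC(=O)/C=C/C(=O)CC(=C)[C@H]1CCC(C)=C[C@H]1O[Si](CC)(CC)CC | intermediate (not isolated)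
14 | methyl (2E)-6-[(1R,2R)-2-hydroxy-4-methylcyclohex-3-en-1-yl]-4-oxohepta-2,6-dienoate | COC(=O)/C=C/C(=O)CC(=C)[C@H]1CCC(C)=C[C@H]1O | intermediate
15 | methyl (2E)-6-[(1R)-4-methyl-2-oxocyclohex-3-en-1-yl]-4-oxohepta-2,6-dienoate | COC(=O)/C=C/C(=O)CC(=C)[C@H]1CCC(C)=CC1=O | intermediate
16 | methyl 2-[(1S,4aR,8aS)-8a-hydroxy-7-methyl-4-methylidene-2-oxo-1,2,3,4,4a,5,6,8a-octahydronaphthalen-1-yl]acetate | COC(=O)C[C@@H]1C(=O)CC(=C)[C@H]2CCC(C)=C[C@@]12O | intermediate
17 | methyl 2-[(1R,2S,4aR,8aS)-2,8a-dihydroxy-7-methyl-4-methylidene-1,2,3,4,4a,5,6,8a-octahydronaphthalen-1-yl]acetate | COC(=O)C[C@@H]1[C@@H](O)CC(=C)[C@H]2CCC(C)=C[C@@]12O | intermediate (not isolated)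
18 | (3aS,5aR,9aS,9bR)-9a-hydroxy-8-methyl-5-methylidene-3a,4,5,5a,6,7,9a,9b-octahydronaphtho[2,1-b]furan-2(1H)-one | O=C1C[C@@H]2[C@@H](O1)CC(=C)[C@H]3CCC(C)=C[C@@]23O | intermediate
19 | (3aR,5Z,9Z,11aS)-6,10-dimethyl-3,3a,7,8,11,11a-hexahydrocyclodeca[b]furan-2,4-dione | C1C(=O)O[C@H]2C/C(C)=C\CC/C(C)=C\C(=O)[C@H]12 | intermediate
20 | (3aR,6S,9Z,11aS)-6,10-dimethyl-6-(4,4,5,5-tetramethyl-1,3,2-dioxaborolan-2-yl)-3,3a,5,6,7,8,11,11a-octahydrocyclodeca[b]furan-2,4-dione | C1C(=O)O[C@H]2C/C(C)=C\CC[C@@](C)(B3OC(C)(C)C(C)(C)O3)CC(=O)[C@H]12 | intermediate (not isolated)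
21 | (3aR,6R,9Z,11aS)-6-hydroxy-6,10-dimethyl-3,3a,5,6,7,8,11,11a-octahydrocyclodeca[b]furan-2,4-dione | C1C(=O)O[C@H]2C/C(C)=C\CC[C@@](C)(O)CC(=O)[C@H]12 | intermediate
22 | (3aS,4S,6R,9Z,11aS)-4,6-dihydroxy-6,10-dimethyl-3a,4,5,6,7,8,11,11a-octahydrocyclodeca[b]furan-2(3H)-one | C1C(=O)O[C@H]2C/C(C)=C\CC[C@@](C)(O)C[C@H](O)[C@H]12 | intermediate
23 | (3aS,4S,6R,9Z,11aS)-3-[(dimethylamino)methyl]-4,6-dihydroxy-6,10-dimethyl-3a,4,5,6,7,8,11,11a-octahydrocyclodeca[b]furan-2(3H)-one (C3 epimers) | CN(C)CC1C(=O)O[C@H]2C/C(C)=C\CC[C@@](C)(O)C[C@H](O)[C@H]12 | intermediate (not isolated)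
24 | {[(3aS,4S,6R,9Z,11aS)-4,6-dihydroxy-6,10-dimethyl-2-oxo-2,3,3a,4,5,6,7,8,11,11a-decahydrocyclodeca[b]furan-3-yl]methyl}trimethylammonium iodide | C[N+](C)(C)CC1C(=O)O[C@H]2C/C(C)=C\CC[C@@](C)(O)C[C@H](O)[C@H]12.[I-] | intermediate (not isolated)
25 | (3aS,4S,6R,9Z,11aS)-4,6-dihydroxy-6,10-dimethyl-3-methylidene-3a,4,5,6,7,8,11,11a-octahydrocyclodeca[b]furan-2(3H)-one | C=C1C(=O)O[C@H]2C/C(C)=C\CC[C@@](C)(O)C[C@H](O)[C@H]12 | intermediate
26 | (2Z)-2-[(acetyloxy)methyl]but-2-enoic 2,4,6-trichlorobenzoic anhydride | CC(=O)OC/C(=C/C)C(=O)OC(=O)c1c(Cl)cc(Cl)cc1Cl | intermediate (not isolated)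
27 | (3aR,4S,6R,9Z,11aS)-6-hydroxy-6,10-dimethyl-3-methylidene-2-oxo-2,3,3a,4,5,6,7,8,11,11a-decahydrocyclodeca[b]furan-4-yl (2Z)-2-[(acetyloxy)methyl]but-2-enoate | C=C1C(=O)O[C@H]2C/C(C)=C\CC[C@@](C)(O)C[C@H](OC(=O)/C(=C\C)COC(C)=O)[C@H]12 | intermediate
28 | (3aR,4S,6R,9E,11aS)-6-hydroxy-10-(hydroxymethyl)-6-methyl-3-methylidene-2-oxo-2,3,3a,4,5,6,7,8,11,11a-decahydrocyclodeca[b]furan-4-yl (2Z)-2-[(acetyloxy)methyl]but-2-enoate | C=C1C(=O)O[C@H]2C/C(CO)=C\CC[C@@](C)(O)C[C@H](OC(=O)/C(=C\C)COC(C)=O)[C@H]12 | target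

**Totals and risks**
Total step count: 16. Longest linear sequence: 13 steps (6 → 28, steps 4–16); the side chain is 3 steps (1 → 5).

Step 11 (the proposed ring expansion) is the most likely to fail: the alkoxy radical may fragment unselectively, or the hydrogen may return to C9 to leave the exo-methylene isomer. The fallback uses known chemistry and sets out from 18. PhI(OAc)2 and I2 under visible light in cyclohexane/CH2Cl2 form the hypoiodite, whose alkoxy radical cleaves the same fusion bond; iodine traps the allyl radical at its primary end to give (3aR,5Z,9E,11aS)-10-(iodomethyl)-6-methyl-3,3a,7,8,11,11a-hexahydrocyclodeca[b]furan-2,4-dione F1. Reduction of the C–I bond with Bu3SnH and azobisisobutyronitrile in benzene at 80 °C then comes back to the route at 19.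

Step 9 (reductive aldol) may suffer from isomerisation of the β,γ-unsaturated ketone, from reduction of the ring enone, or from a poor cis/trans ratio. The fallback sets out from 15 and separates the two events. RhCl(PPh3)3-catalysed 1,4-hydrosilylation with Et3SiH gives methyl (3Z)-6-[(1R)-4-methyl-2-oxocyclohex-3-en-1-yl]-4-[(triethylsilyl)oxy]hepta-3,6-dienoate F2. An intramolecular Mukaiyama aldol addition (TiCl4, CH2Cl2, −78 °C) then closes ring B and comes back at 16.

Step 12 (asymmetric β-borylation of a hindered ten-membered enone) may be slow or poorly face-selective. The fallback sets out from 19. Amine-salt-catalysed nucleophilic epoxidation (H2O2, a 9-amino-9-deoxy-epi-cinchona alkaloid bis(trifluoroacetate), dioxane, 35 °C) gives (3aR,5R,6R,9Z,11aS)-5,6-epoxy-6,10-dimethyl-3,3a,5,6,7,8,11,11a-octahydrocyclodeca[b]furan-2,4-dione F3. Reductive opening of the Cα–O bond with SmI2 in THF/MeOH at −90 °C comes back at 21.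

**Further compounds**
F1 | step 11 | (3aR,5Z,9E,11aS)-10-(iodomethyl)-6-methyl-3,3a,7,8,11,11a-hexahydrocyclodeca[b]furan-2,4-dione | C1C(=O)O[C@H]2C/C(CI)=C\CC/C(C)=C\C(=O)[C@H]12
F2 | step 9 | methyl (3Z)-6-[(1R)-4-methyl-2-oxocyclohex-3-en-1-yl]-4-[(triethylsilyl)oxy]hepta-3,6-dienoate | COC(=O)C/C=C(/CC(=C)[C@H]1CCC(C)=CC1=O)O[Si](CC)(CC)CC
F3 | step 12 | (3aR,5R,6R,9Z,11aS)-5,6-epoxy-6,10-dimethyl-3,3a,5,6,7,8,11,11a-octahydrocyclodeca[b]furan-2,4-dione | C1C(=O)O[C@H]2C/C(C)=C\CC[C@@]3(C)O[C@H]3C(=O)[C@H]12
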